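## Retrosynthetic overview
1. The target comes from its 14-deoxy precursor, in which C1=C10 is ring-trans. A last-step SeO2 allylic oxidation installs 14-OH and turns C1=C10 ring-cis.
2. The 4-hydroxy-5-ene / γ-ylidene butenolide comes from a 4,5-epoxy-7(11)-en-12,6-olide by vinylogous E1cB opening. The C4–O bond is never broken.
3. Ring order: the ten-membered carbocycle forms first, by closing C6–C7 (C1–C10 of the farnesane chain) in an acyclic epoxy aldehyde / alkenyl bromide. The γ-lactone forms second, by O6 attacking C12. Both closures and the opening in line 2 run in one operation.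
4. The acyclic oxidised farnesane comes from three C5 units: a bromo-formyl acrylate (C7, C8, C11–C13) and prenal used twice. Two catalyst-controlled vinylogous aldols join them and set C8 and C2. Sharpless epoxidation sets C4.

Assumption: germacrane numbering is used throughout. C6 is the lactone-oxygen carbon, C7 the butenolide β-carbon, C8 the angelate carbon and C2 the acetate carbon. C10/C14 are the olefin carbon and its CH3/CH2OH, and C4/C15 are the carbinol carbon and its methyl. C11, C12 and C13 are the lactone α-carbon, the carbonyl and CH2OAc. Preparation of the known ligand N-tosyl-D-tryptophan is not counted.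

## Route

Step 1
Reactants: 1 ethyl bromopyruvate
Product: 2 ethyl 3-acetoxy-2-oxopropanoate
Conditions: KOAc, acetone, 0 °C to rt
Reagents that add atoms: potassium acetate, CC(=O)[O-].[K+]
Why: SN2 displacement of the keto-activated primary bromide by acetate puts the C13 acetate in place at the start; no stereocentre is formed.

Step 2
Reactants: 2 ethyl 3-acetoxy-2-oxopropanoate (2 equiv); 3 (triphenylphosphoranylidene)acetaldehyde
Product: 4 ethyl (E)-2-(acetoxymethyl)-4-oxobut-2-enoate
Conditions: PhMe, 60 °C, slow addition of 3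
Reagents that add atoms: none
Why: Wittig olefination, in which the α-keto ester is as electrophilic as an aldehyde toward the stabilised formyl ylide, excess 2 with slow ylide addition suppresses a second homologation, and the ylide preference places CHO trans to CO2Et (C8 cis to C13).

Step 3
Reactants: 4 ethyl (E)-2-(acetoxymethyl)-4-oxobut-2-enoate
Product: 6 ethyl (Z)-2-(acetoxymethyl)-3-bromo-4-oxobut-2-enoate, via dibromide 5 (not isolated)
Conditions: Br2, CH2Cl2, 0 °C to rt; then Et3N, 0 °C
Reagents that add atoms: bromine, BrBr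
Why: Bromination–dehydrobromination (E1cB), in which Et3N removes H7 (α to CHO) and expels the C11 bromide, and the dipole-minimised isomer with CHO trans to CO2Et (Br cis to CO2Et) prevails; the other isomer is lost after step 5 because its C8 alcohol lactonises.

Step 4
Reactants: 7 prenal (3-methylbut-2-enal)
Product: 8 (E)-1-(tert-butyldimethylsilyloxy)-3-methylbuta-1,3-diene
Conditions: TBSOTf, Et3N, Et2O, 0 °C
Reagents that add atoms: tert-butyldimethylsilyl triflate, CC(C)(C)[Si](C)(C)OS(=O)(=O)C(F)(F)F
Why: Soft enolisation, in which O-silylation and γ-deprotonation give the cross-conjugated silyl dienol ether used in both chain extensions.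

Step 5
Reactants: 6 ethyl (Z)-2-(acetoxymethyl)-3-bromo-4-oxobut-2-enoate; 8 (E)-1-(tert-butyldimethylsilyloxy)-3-methylbuta-1,3-diene
Product: 9 ethyl (2Z,4S,6E)-2-(acetoxymethyl)-3-bromo-4-hydroxy-6-methyl-8-oxoocta-2,6-dienoate
Conditions: B-phenyl oxazaborolidinone from N-Ts-D-tryptophan/PhBCl2 (0.5 equiv), iPrOH (1.2 equiv), EtCN, −78 °C
Reagents that add atoms: none
Why: Catalytic asymmetric vinylogous Mukaiyama aldol reaction, in which the boron Lewis acid binds the aldehyde, the indole wall leaves the si face open, and γ-attack of 8 sets C8 as S and delivers the E-enal (C9 trans to C2).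

Step 6
Reactants: 9 ethyl (2Z,4S,6E)-2-(acetoxymethyl)-3-bromo-4-hydroxy-6-methyl-8-oxoocta-2,6-dienoate; 10 angelic acid
Product: 12 ethyl (2Z,4S,6E)-2-(acetoxymethyl)-4-(angeloyloxy)-3-bromo-6-methyl-8-oxoocta-2,6-dienoate, via mixed anhydride 11 (not isolated)
Conditions: 10, 2,4,6-Cl3C6H2COCl, Et3N (1.0 equiv), PhMe, rt; then 9, 60–75 °C
Reagents that add atoms: none
Why: Yamaguchi-type mixed-anhydride esterification without a nucleophilic catalyst, which acylates hindered alcohols with angelic acid without Z-to-E leakage; the near-neutral medium avoids vinylogous E1cB loss of the new ester, and C8 is untouched.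

Step 7
Reactants: 12 ethyl (2Z,4S,6E)-2-(acetoxymethyl)-4-(angeloyloxy)-3-bromo-6-methyl-8-oxoocta-2,6-dienoate; 8 (E)-1-(tert-butyldimethylsilyloxy)-3-methylbuta-1,3-diene
Product: 14 ethyl (2Z,4S,6E,8S,10E)-2-(acetoxymethyl)-4-(angeloyloxy)-3-bromo-8,12-dihydroxy-6,10-dimethyldodeca-2,6,10-trienoate, via enal 13 (not isolated)
Conditions: same oxazaborolidinone (0.5 equiv), iPrOH, EtCN, −78 °C; then MeOH, CeCl3·7H2O, NaBH4, −78 to −40 °C
Reagents that add atoms: none
Why: A second vinylogous Mukaiyama aldol under the same catalyst control (si face; the remote C8 has no influence) sets C2 as S, and Luche 1,2-reduction in the same flask turns the new E-enal into the allylic alcohol without touching the esters or the bromide.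

Step 8
Reactants: 14 ethyl (2Z,4S,6E,8S,10E)-2-(acetoxymethyl)-4-(angeloyloxy)-3-bromo-8,12-dihydroxy-6,10-dimethyldodeca-2,6,10-trienoate
Product: 15 ethyl (2Z,4S,6E,8S,10R,11R)-2-(acetoxymethyl)-4-(angeloyloxy)-3-bromo-10,11-epoxy-8,12-dihydroxy-6,10-dimethyldodeca-2,6-dienoate
Conditions: Ti(OiPr)4 (0.3 equiv), D-(−)-DET (0.36 equiv), tBuOOH, 4 Å MS, CH2Cl2, −25 °C
Reagents that add atoms: tert-butyl hydroperoxide, CC(C)(C)OO
Why: Sharpless asymmetric epoxidation, in which D-(−)-tartrate gives the R,R-epoxide of the geraniol-type E-allylic alcohol (C4 = R, C5 = R), while the S-configured C2 carbinol is the slow-reacting enantiomer for this tartrate and its olefin carries a cis methyl, so C1=C10 stays intact.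

Step 9
Reactants: 15 ethyl (2Z,4S,6E,8S,10R,11R)-2-(acetoxymethyl)-4-(angeloyloxy)-3-bromo-10,11-epoxy-8,12-dihydroxy-6,10-dimethyldodeca-2,6-dienoate
Product: 17 ethyl (2Z,4S,6E,8S,10R,11S)-8-acetoxy-2-(acetoxymethyl)-4-(angeloyloxy)-3-bromo-10,11-epoxy-6,10-dimethyl-12-oxododeca-2,6-dienoate, via hydroxy aldehyde 16 (not isolated)
Conditions: TEMPO (0.1 equiv), PhI(OAc)2 (1.1 equiv), CH2Cl2, rt; then pyridine, Ac2O, DMAP (cat.), 0 °C
Reagents that add atoms: acetic anhydride, CC(=O)OC(C)=O
Why: Oxoammonium (TEMPO) oxidation selects the primary alcohol, the trans-epoxide forbids a six-membered lactol and hence over-oxidation, and acetylation of the remaining C2 alcohol follows; no stereocentre changes (the C5 label becomes S only through priority rules).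

Step 10
Reactants: 17 ethyl (2Z,4S,6E,8S,10R,11S)-8-acetoxy-2-(acetoxymethyl)-4-(angeloyloxy)-3-bromo-10,11-epoxy-6,10-dimethyl-12-oxododeca-2,6-dienoate
Product: 20 (1(10)E,2S,4R,5E,8S)-2,13-diacetoxy-8-angeloyloxy-4-hydroxygermacra-1(10),5,7(11)-trien-12,6-olide, via hydroxy ester 18 (not isolated), via epoxy butenolide 19 (not isolated)
Conditions: CrCl2 (10 equiv), NiCl2 (0.1 equiv), DMF/THF, 17 added over 12 h (final 2 mM), rt; aq. EDTA work-up; crude, DBU (1.2 equiv), CH2Cl2, −20 to 0 °C
Reagents that add atoms: none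
Why: Nozaki–Hiyama–Kishi macrocyclisation followed by lactonisation and vinylogous E1cB, in which zerovalent nickel inserts into the activated C7–Br bond, the alkenylchromium adds to the epoxy aldehyde (pre-folded by its E-olefin and trans-epoxide) to close C6–C7, the C6 oxygen sits cis to CO2Et and lactonises, and DBU removes the butenolide γ-H6 so that the furanolate opens the epoxide at C5; the C6 epimer mixture and C5 are erased, C4 keeps its oxygen and stays R, and the ring holds C4 syn to C7 (5E), as in glaucolide-to-hirsutinolide conversions.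

Step 11
Reactants: 20 (1(10)E,2S,4R,5E,8S)-2,13-diacetoxy-8-angeloyloxy-4-hydroxygermacra-1(10),5,7(11)-trien-12,6-olide
Product: 21 CNP0165707.1, (2S,4R,5E,8S)-2,13-diacetoxy-8-angeloyloxy-4,14-dihydroxygermacra-1(10),5,7(11)-trien-12,6-olide with C9 cis to C2 on C1=C10
Conditions: SeO2 (0.5 equiv), tBuOOH (3 equiv), CH2Cl2, rt
Reagents that add atoms: tert-butyl hydroperoxide, CC(C)(C)OO (oxygen relayed through SeO2, O=[Se]=O)
Why: SeO2 allylic oxidation (ene reaction at C1 taking H from C14, then [2,3]-sigmatropic shift) acts on the only electron-rich olefin; C9 is shielded and deactivated by C8-OAng, and the [2,3] step places CH2OH trans to C2 and so turns the ring olefin cis, as in prenyl acetate oxidation and in parthenolide to melampomagnolide B.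

## Compound list
1 | ethyl bromopyruvate | CCOC(=O)C(=O)CBr | starting material
2 | ethyl 3-acetoxy-2-oxopropanoate | CCOC(=O)C(=O)COC(C)=O | intermediate
3 | (triphenylphosphoranylidene)acetaldehyde | O=CC=P(c1ccccc1)(c1ccccc1)c1ccccc1 | starting material
4 | ethyl (E)-2-(acetoxymethyl)-4-oxobut-2-enoate | O=C/C=C(\COC(C)=O)C(=O)OCC | intermediate
5 | ethyl 2-(acetoxymethyl)-2,3-dibromo-4-oxobutanoate (diastereomer mixture, not isolated) | O=CC(Br)C(Br)(COC(C)=O)C(=O)OCC | intermediate
6 | ethyl (Z)-2-(acetoxymethyl)-3-bromo-4-oxobut-2-enoate | O=C/C(Br)=C(\COC(C)=O)C(=O)OCC | intermediate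
7 | prenal | CC(C)=CC=O | starting material
8 | (E)-1-(tert-butyldimethylsilyloxy)-3-methylbuta-1,3-diene | C=C(C)/C=C/O[Si](C)(C)C(C)(C)C | intermediate
9 | C8-(S) alcohol, C2 enal (octadienoate of step 5) | O=C/C=C(\C)C[C@H](O)/C(Br)=C(\COC(C)=O)C(=O)OCC | intermediate
10 | angelic acid | C/C=C(/C)C(=O)O | starting material
11 | angelic 2,4,6-trichlorobenzoic anhydride (not isolated) | C/C=C(/C)C(=O)OC(=O)c1c(Cl)cc(Cl)cc1Cl | intermediate
12 | C8-(S) angelate, C2 enal | O=C/C=C(\C)C[C@H](OC(=O)/C(C)=C\C)/C(Br)=C(\COC(C)=O)C(=O)OCC | intermediate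
13 | C2-(S) alcohol, C6 enal (not isolated) | O=C/C=C(\C)C[C@H](O)/C=C(\C)C[C@H](OC(=O)/C(C)=C\C)/C(Br)=C(\COC(C)=O)C(=O)OCC | intermediate
14 | C2,C6-diol | OC/C=C(\C)C[C@H](O)/C=C(\C)C[C@H](OC(=O)/C(C)=C\C)/C(Br)=C(\COC(C)=O)C(=O)OCC | intermediate
15 | (4R,5R)-epoxy diol | OC[C@H]1O[C@]1(C)C[C@H](O)/C=C(\C)C[C@H](OC(=O)/C(C)=C\C)/C(Br)=C(\COC(C)=O)C(=O)OCC | intermediate
16 | epoxy aldehyde with free C2-OH (not isolated) | O=C[C@H]1O[C@]1(C)C[C@H](O)/C=C(\C)C[C@H](OC(=O)/C(C)=C\C)/C(Br)=C(\COC(C)=O)C(=O)OCC | intermediate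
17 | cyclisation precursor: epoxy aldehyde, C2 acetate, C7 bromide | O=C[C@H]1O[C@]1(C)C[C@H](OC(C)=O)/C=C(\C)C[C@H](OC(=O)/C(C)=C\C)/C(Br)=C(\COC(C)=O)C(=O)OCC | intermediate
18 | ten-membered C6 hydroxy ethyl ester (C6 epimers, formed as its chromium alkoxide, not isolated) | C/C=C(/C)C(=O)O[C@H]1C/C(C)=C/[C@@H](OC(C)=O)C[C@@]2(C)O[C@@H]2C(O)/C1=C(/COC(C)=O)C(=O)OCC | intermediate
19 | (4R,5R)-4,5-epoxygermacra-1(10),7(11)-dien-12,6-olide (C6 epimers, not isolated) | C/C=C(/C)C(=O)O[C@H]1C/C(C)=C/[C@@H](OC(C)=O)C[C@@]2(C)O[C@@H]2C3OC(=O)C(COC(C)=O)=C31 | intermediate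
20 | 14-deoxy precursor, C1=C10 ring-trans | C/C=C(/C)C(=O)O[C@H]1C/C(C)=C/[C@@H](OC(C)=O)C[C@@](C)(O)/C=C2/OC(=O)C(COC(C)=O)=C21 | intermediate
21 | CNP0165707.1 | C/C=C(/C)C(=O)O[C@H]1C/C(CO)=C\[C@@H](OC(C)=O)C[C@@](C)(O)/C=C2/OC(=O)C(COC(C)=O)=C21 | target

## Step count and risk
Total step count: 11. Longest linear sequence: 10 (steps 1–3 and 5–11).

**Step 10 is the most likely to fail.**
- The alkenyl bromide is fully substituted and must close a ten-membered ring.
- Divalent chromium may reductively open the epoxy aldehyde.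
- The alkenylchromium may expel the C8 angelate to give an allene.

The fallback reverses the order of epoxidation and ring closure. It sets out from enal 13, isolated by leaving out the borohydride quench of step 7. Ac2O/pyridine converts it into the enal acetate F1. CrCl2/NiCl2 closure on this robust enal, with spontaneous lactonisation, gives the 1(10),4,7(11)-trien-12,6-olide F2. C4=C5 is then epoxidised with the D-fructose-derived Shi ketone and 2KHSO5·KHSO4·K2SO4, a reagent-controlled method that gives R,R-epoxides of trisubstituted E-olefins. Selectivity over C1=C10 is expected to be only modest, and any 1,10-epoxide is separated. The fallback returns to the route at 19, which DBU converts into 20.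

**Step 11 comes next.**
- Oxidation may occur at C9 instead of C14.
- C14 may be over-oxidised to the aldehyde.
- The olefin may react slowly because it sits next to the C2 acetate.

The fallback sets out from 20 and replaces the selenium chemistry by photo-oxygenation and transposition. The singlet-oxygen ene reaction (O2, tetraphenylporphyrin, hν, CH2Cl2) abstracts H from the methyl on the crowded side of the olefin and gives the 1-hydroperoxy-10(14)-ene F3. PPh3 reduces it to the allylic alcohol F4. Re2O7-catalysed 1,3-transposition then moves the oxygen to the primary C14 position, with the trisubstituted olefin carrying CH2OH trans to C2. This returns to the route at 21.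

**Step 5 is third.** The asymmetric vinylogous aldol is untested on a fully substituted α-bromo enal with this 3-methyl dienol ether. The fallback sets out from 6 and 8 and replaces asymmetric catalysis by resolution. BF3·OEt2 in CH2Cl2 at −78 °C gives the racemic aldol F5. Candida antarctica lipase B with vinyl acetate converts the R enantiomer (large alkenyl bromide group, medium CH2 group) into its acetate F6. The S alcohol is left unreacted, and this is where the fallback returns to the route at 9.

## Further compounds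
F1 | step 10 | enal acetate (C2-OAc, C6 enal, C7 bromide) | O=C/C=C(\C)C[C@H](OC(C)=O)/C=C(\C)C[C@H](OC(=O)/C(C)=C\C)/C(Br)=C(\COC(C)=O)C(=O)OCC
F2 | step 10 | (2S,8S)-2,13-diacetoxy-8-angeloyloxygermacra-1(10)E,4E,7(11)-trien-12,6-olide (C6 epimers) | C/C=C(/C)C(=O)O[C@H]1C/C(C)=C/[C@@H](OC(C)=O)C/C(C)=C/C2OC(=O)C(COC(C)=O)=C21
F3 | step 11 | 1-hydroperoxy-10(14)-ene (C1 epimers) | C/C=C(/C)C(=O)O[C@H]1CC(=C)C(OO)[C@@H](OC(C)=O)C[C@@](C)(O)/C=C2/OC(=O)C(COC(C)=O)=C21
F4 | step 11 | 1-hydroxy-10(14)-ene (C1 epimers) | C/C=C(/C)C(=O)O[C@H]1CC(=C)C(O)[C@@H](OC(C)=O)C[C@@](C)(O)/C=C2/OC(=O)C(COC(C)=O)=C21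
F5 | step 5 | racemic aldol (rac-9) | O=C/C=C(\C)CC(O)/C(Br)=C(\COC(C)=O)C(=O)OCC
F6 | step 5 | (R)-C8 acetate | O=C/C=C(\C)C[C@@H](OC(C)=O)/C(Br)=C(\COC(C)=O)C(=O)OCC
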